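**Strategy.** The cycloheptane ring of the target is the ring of (S)-carvone enlarged by one carbon: the methyl-bearing CH (C-6), the CHOH, the CH2, both lactone-fused carbons and the ester-bearing CH (C-8, the old ketone) are carvone's ring, the methylene lactone is its oxidised isopropenyl group, and only C-7, the carbinol carbon carrying the crotonoyl group, is missing. Everything rests on the C-6–C-7 bond. A trans-fused keto lactone from carvone is homologated with trimethylsilyldiazomethane: the diazo carbon adds to the ketone, C-6 migrates to it, and the seven-membered ring closes as a regiodefined enol silane. Oxygenation, crotonylation and a Chan acyl shift then complete C-7.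

Key step: step 9

Remark on numbering: cycloheptane compounds carry the cyclohepta[b]furan locants of the target (O-1, C-2 lactone carbonyl, C-3 methylidene carbon, C-3a, C-4 CH2, C-5 CHOH, C-6 CHMe, C-7 carbinol carbon, C-8 ester CH, C-8a). Cyclohexane compounds keep carvone numbering, in which C-1, C-2, C-3, C-4, C-5 and C-6 become C-8, C-6, C-5, C-4, C-3a and C-8a. TBS = tert-butyldimethylsilyl.

Step 1
Reactants: 1 (S)-(+)-carvone
Product: 2 (1S,5S)-cis-carveol
Conditions: NaBH4, CeCl3·7H2O, MeOH, −78 → 0 °C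
Reagents that add atoms: none
Why: Luche 1,2-reduction of the enone, in which hydride should add to the half-chair with the isopropenyl group equatorial so that the new C-1 hydroxyl is pseudoequatorial and cis to the isopropenyl group.

Step 2
Reactants: 2 (1S,5S)-cis-carveol
Product: 3 (1S,2S,4R,6R)-1-methyl-4-(prop-1-en-2-yl)-7-oxabicyclo[4.1.0]heptan-2-ol
Conditions: VO(acac)2 (2 mol %), t-BuOOH, CH2Cl2, 0 °C → rt
Reagents that add atoms: tert-butyl hydroperoxide, CC(C)(C)OO
Why: Hydroxyl-directed vanadium-catalysed epoxidation should deliver oxygen to the ring alkene on the face of the allylic hydroxyl and spare the isopropenyl group, which places the future C-5 oxygen cis to the isopropenyl group.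

Step 3
Reactants: 3 (1S,2S,4R,6R)-1-methyl-4-(prop-1-en-2-yl)-7-oxabicyclo[4.1.0]heptan-2-ol
Product: 4 (1R,4S,6R)-1-methyl-4-(prop-1-en-2-yl)-7-oxabicyclo[4.1.0]heptan-2-one
Conditions: (n-Pr4N)RuO4 (5 mol %), N-methylmorpholine N-oxide, 4 Å molecular sieves, CH2Cl2, rt
Reagents that add atoms: none
Why: Perruthenate-catalysed oxidation of the secondary alcohol is neutral and should leave the epoxide and the alkene untouched.

Step 4
Reactants: 4 (1R,4S,6R)-1-methyl-4-(prop-1-en-2-yl)-7-oxabicyclo[4.1.0]heptan-2-one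
Product: 5 (2S,3R,5S)-3-hydroxy-2-methyl-5-(prop-1-en-2-yl)cyclohexan-1-one
Conditions: SmI2 (2.2 equiv), THF/MeOH, −90 °C
Reagents that add atoms: none
Why: Reductive cleavage of the Cα–O bond of the α,β-epoxy ketone by SmI2 keeps the C-3 oxygen, and protonation of the samarium enolate together with the thermodynamic preference of the epimerisable C-2 centre should place the methyl equatorial, trans to the hydroxyl.

Step 5
Reactants: 5 (2S,3R,5S)-3-hydroxy-2-methyl-5-(prop-1-en-2-yl)cyclohexan-1-one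
Product: 6 (2S,3R,5S)-3-[(tert-butyldimethylsilyl)oxy]-2-methyl-5-(prop-1-en-2-yl)cyclohexan-1-one
Conditions: TBSCl, imidazole, DMF, rt
Reagents that add atoms: tert-butyldimethylsilyl chloride, CC(C)(C)[Si](C)(C)Cl
Why: Standard silylation of the equatorial secondary alcohol, which also blocks β-elimination and hemiketal formation in the later steps.

Step 6
Reactants: 6 (2S,3R,5S)-3-[(tert-butyldimethylsilyl)oxy]-2-methyl-5-(prop-1-en-2-yl)cyclohexan-1-one
Product: 8 (2S,3R,5R,6R)-3-[(tert-butyldimethylsilyl)oxy]-6-hydroxy-2-methyl-5-(prop-1-en-2-yl)cyclohexan-1-one, via lithium enolate 7 (not isolated)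
Conditions: LiN(i-Pr)2, THF, −78 °C; then 2-(phenylsulfonyl)-3-phenyloxaziridine, −78 °C; aq. NH4Cl
Reagents that add atoms: 2-(phenylsulfonyl)-3-phenyloxaziridine, O=S(=O)(c1ccccc1)N1OC1c1ccccc1
Why: Kinetic deprotonation at the CH2 (C-6) and oxaziridine hydroxylation of the enolate anti to the neighbouring isopropenyl group should give the trans, equatorial α'-hydroxyl, which is also the thermodynamically preferred epimer.

Step 7
Reactants: 8 (2S,3R,5R,6R)-3-[(tert-butyldimethylsilyl)oxy]-6-hydroxy-2-methyl-5-(prop-1-en-2-yl)cyclohexan-1-one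
Product: 9 (2S,3R,5R,6R)-3-[(tert-butyldimethylsilyl)oxy]-6-hydroxy-5-(3-hydroxyprop-1-en-2-yl)-2-methylcyclohexan-1-one
Conditions: SeO2 (0.3 equiv), t-BuOOH, CH2Cl2, rt
Reagents that add atoms: tert-butyl hydroperoxide, CC(C)(C)OO
Why: Catalytic SeO2 allylic oxidation (ene reaction, then 2,3-shift) should hydroxylate the methyl group of the 1,1-disubstituted alkene, and any enal formed by over-oxidation converges in step 8.

Step 8
Reactants: 9 (2S,3R,5R,6R)-3-[(tert-butyldimethylsilyl)oxy]-6-hydroxy-5-(3-hydroxyprop-1-en-2-yl)-2-methylcyclohexan-1-one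
Product: 11 (3aR,5R,6S,7aR)-5-[(tert-butyldimethylsilyl)oxy]-6-methyl-3-methylidenehexahydro-1-benzofuran-2,7-dione, via lactol 10 (not isolated)
Conditions: TEMPO (0.2 equiv), PhI(OAc)2 (2.5 equiv), CH2Cl2, rt
Reagents that add atoms: none
Why: Oxoammonium oxidation is selective for the primary allylic alcohol, whose enal should close onto the trans-diequatorial C-6 hydroxyl to a lactol that is oxidised on to the trans-fused α-methylene lactone (oxidative lactonisation).

Step 9
Reactants: 11 (3aR,5R,6S,7aR)-5-[(tert-butyldimethylsilyl)oxy]-6-methyl-3-methylidenehexahydro-1-benzofuran-2,7-dione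
Product: 13 (3aR,5R,6R,8aR)-5-[(tert-butyldimethylsilyl)oxy]-6-methyl-3-methylidene-8-[(trimethylsilyl)oxy]-3,3a,4,5,6,8a-hexahydro-2H-cyclohepta[b]furan-2-one, via keto silane 12 (not isolated)
Conditions: Me3SiCHN2 (1.2 equiv), Sc(OTf)3 (10 mol %), CH2Cl2, −78 → 23 °C
Reagents that add atoms: trimethylsilyldiazomethane, C[Si](C)(C)C=[N+]=[N-]
Why: The scandium-activated ketone of 11 is attacked by the nucleophilic diazo carbon to give a β-oxido diazonium betaine, in which loss of N2 is coupled to a 1,2-shift of C-6 from the former carbonyl carbon (C-8) to the new carbon (C-7), and a 1,3-silyl shift from C-7 to oxygen then gives enol silane 13. The closest known reaction type is the Lewis-acid-catalysed one-carbon homologation of cycloalkanones with a silyl diazomethane (a Tiffeneau–Demjanov-type ring enlargement). The cycloheptene ring is closed by ring enlargement, that is by migration of a ring bond of the six-membered ketone onto the exocyclic diazo-derived carbon and not by cyclisation of an open chain, and the lactone ring is untouched. No new stereocentre is formed, because C-7 ends as an sp2 carbon and C-6 migrates with retention, so its methyl stays trans to the C-5 silyloxy group. The step needs migration of C-6 and not of C-8a, which the lactone oxygen on C-8a should secure, since an acyloxy-bearing carbon held in the trans-fused five-membered ring is the poorer migrating group. It also needs a single homologation at the ketone only, which the conversion of the keto silane into the unreactive enol silane and the low temperature (slow dipolar cycloaddition to the methylene lactone) should provide.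

Step 10
Reactants: 13 (3aR,5R,6R,8aR)-5-[(tert-butyldimethylsilyl)oxy]-6-methyl-3-methylidene-8-[(trimethylsilyl)oxy]-3,3a,4,5,6,8a-hexahydro-2H-cyclohepta[b]furan-2-one
Product: 16 (3aR,5R,6R,7R,8aR)-5-[(tert-butyldimethylsilyl)oxy]-7-hydroxy-6-methyl-3-methylidenehexahydro-2H-cyclohepta[b]furan-2,8(3H)-dione, via silyloxy epoxide 14 (not isolated), via silyloxy ketone 15 (not isolated)
Conditions: dimethyldioxirane, acetone/CH2Cl2, −78 → 0 °C; then AcOH, THF/H2O, 0 °C
Reagents that add atoms: dimethyldioxirane, CC1(C)OO1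
Why: Rubottom oxidation of the electron-rich enol silane (the methylene lactone is too electron-poor to compete) puts oxygen on C-7 regiospecifically, expected anti to the C-6 methyl, although the C-7 configuration is of no consequence because the centre is planarised again in step 12.

Step 11
Reactants: 16 (3aR,5R,6R,7R,8aR)-5-[(tert-butyldimethylsilyl)oxy]-7-hydroxy-6-methyl-3-methylidenehexahydro-2H-cyclohepta[b]furan-2,8(3H)-dione
Product: 17 (3aR,5R,6R,7R,8aR)-5-[(tert-butyldimethylsilyl)oxy]-6-methyl-3-methylidene-2,8-dioxooctahydro-2H-cyclohepta[b]furan-7-yl (E)-but-2-enoate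
Conditions: (E)-but-2-enoic anhydride, DMAP (cat.), pyridine, CH2Cl2, 0 °C
Reagents that add atoms: (E)-but-2-enoic anhydride, C/C=C/C(=O)OC(=O)/C=C/C
Why: DMAP-catalysed acylation of the only free hydroxyl places the four crotonoyl carbons on the C-7 oxygen, ready for transfer to carbon.

Step 12
Reactants: 17 (3aR,5R,6R,7R,8aR)-5-[(tert-butyldimethylsilyl)oxy]-6-methyl-3-methylidene-2,8-dioxooctahydro-2H-cyclohepta[b]furan-7-yl (E)-but-2-enoate
Product: 19 (3aR,5R,6S,7R,8aR)-7-[(E)-but-2-enoyl]-5-[(tert-butyldimethylsilyl)oxy]-7-hydroxy-6-methyl-3-methylidenehexahydro-2H-cyclohepta[b]furan-2,8(3H)-dione, via lithium enolate 18 (not isolated)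
Conditions: LiN(SiMe3)2 (1.1 equiv), THF, −78 °C; then AcOH, −78 °C
Reagents that add atoms: none
Why: Chan rearrangement, in which the C-7 enolate attacks the carbonyl of its own crotonate through a three-membered transition state and the acyl group moves from oxygen to carbon on the face anti to the pseudoaxial C-6 methyl, so that the crotonoyl group should end trans and the tertiary hydroxyl cis to that methyl, driven by formation of the stabilised tertiary alkoxide.

Step 13
Reactants: 19 (3aR,5R,6S,7R,8aR)-7-[(E)-but-2-enoyl]-5-[(tert-butyldimethylsilyl)oxy]-7-hydroxy-6-methyl-3-methylidenehexahydro-2H-cyclohepta[b]furan-2,8(3H)-dione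
Product: 20 (3aR,5R,6S,7S,8S,8aR)-7-[(E)-but-2-enoyl]-5-[(tert-butyldimethylsilyl)oxy]-7,8-dihydroxy-6-methyl-3-methylideneoctahydro-2H-cyclohepta[b]furan-2-one
Conditions: NaBH4, MeOH/CH2Cl2, −78 °C
Reagents that add atoms: none
Why: Borohydride should reduce the saturated, doubly α-oxygenated C-8 ketone faster than the conjugated crotonoyl ketone or the lactone, with hydride entering anti to the crotonoyl group on the adjacent quaternary C-7 (chelate-type control by the C-7 hydroxyl) to give the 7,8-trans diol.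

Step 14
Reactants: 20 (3aR,5R,6S,7S,8S,8aR)-7-[(E)-but-2-enoyl]-5-[(tert-butyldimethylsilyl)oxy]-7,8-dihydroxy-6-methyl-3-methylideneoctahydro-2H-cyclohepta[b]furan-2-one; 21 (R)-2-methylbutanoic acid
Product: 22 (3aR,5R,6S,7S,8S,8aR)-7-[(E)-but-2-enoyl]-5-[(tert-butyldimethylsilyl)oxy]-7-hydroxy-6-methyl-3-methylidene-2-oxooctahydro-2H-cyclohepta[b]furan-8-yl (2R)-2-methylbutanoate
Conditions: DCC, DMAP, CH2Cl2, 0 °C → rt
Reagents that add atoms: none
Why: Steglich esterification should acylate the secondary C-8 hydroxyl only, since the C-7 hydroxyl is tertiary and the C-5 oxygen is silylated, and the mild conditions should not epimerise the acid.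

Step 15
Reactants: 22 (3aR,5R,6S,7S,8S,8aR)-7-[(E)-but-2-enoyl]-5-[(tert-butyldimethylsilyl)oxy]-7-hydroxy-6-methyl-3-methylidene-2-oxooctahydro-2H-cyclohepta[b]furan-8-yl (2R)-2-methylbutanoate
Product: 23 (3aR,5R,6S,7S,8S,8aR)-7-[(E)-but-2-enoyl]-5,7-dihydroxy-6-methyl-3-methylidene-2-oxooctahydro-2H-cyclohepta[b]furan-8-yl (2R)-2-methylbutanoate
Conditions: HF·pyridine, THF, 0 °C → rt
Reagents that add atoms: none
Why: Buffered fluoride cleavage of the silyl ether is non-basic, so acyl migration, retro-Claisen cleavage of the α-ketol and conjugate addition to the two enone-type groups should be avoided.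

**Compound list**

1 | (S)-(+)-carvone, (5S)-2-methyl-5-(prop-1-en-2-yl)cyclohex-2-en-1-one | C=C(C)[C@H]1CC=C(C)C(=O)C1 | starting material
2 | (1S,5S)-cis-carveol (hydroxyl cis to isopropenyl) | C=C(C)[C@H]1CC=C(C)[C@@H](O)C1 | intermediate
3 | (1S,2S,4R,6R)-1-methyl-4-(prop-1-en-2-yl)-7-oxabicyclo[4.1.0]heptan-2-ol (oxirane oxygen, hydroxyl and isopropenyl all cis) | C=C(C)[C@H]1C[C@H]2O[C@@]2(C)[C@@H](O)C1 | intermediate
4 | (1R,4S,6R)-1-methyl-4-(prop-1-en-2-yl)-7-oxabicyclo[4.1.0]heptan-2-one (oxirane oxygen cis to isopropenyl) | C=C(C)[C@H]1C[C@H]2O[C@@]2(C)C(=O)C1 | intermediate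
5 | (2S,3R,5S)-3-hydroxy-2-methyl-5-(prop-1-en-2-yl)cyclohexan-1-one (all substituents equatorial) | C=C(C)[C@H]1C[C@@H](O)[C@H](C)C(=O)C1 | intermediate
6 | (2S,3R,5S)-3-[(tert-butyldimethylsilyl)oxy]-2-methyl-5-(prop-1-en-2-yl)cyclohexan-1-one | C=C(C)[C@H]1C[C@@H](O[Si](C)(C)C(C)(C)C)[C@H](C)C(=O)C1 | intermediate
7 | lithium enolate of 6 (C-1/C-6 enolate) | [Li+].C=C(C)[C@H]1C[C@@H](O[Si](C)(C)C(C)(C)C)[C@H](C)C([O-])=C1 | intermediate
8 | (2S,3R,5R,6R)-3-[(tert-butyldimethylsilyl)oxy]-6-hydroxy-2-methyl-5-(prop-1-en-2-yl)cyclohexan-1-one | C=C(C)[C@H]1C[C@@H](O[Si](C)(C)C(C)(C)C)[C@H](C)C(=O)[C@@H]1O | intermediate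
9 | (2S,3R,5R,6R)-3-[(tert-butyldimethylsilyl)oxy]-6-hydroxy-5-(3-hydroxyprop-1-en-2-yl)-2-methylcyclohexan-1-one | C=C(CO)[C@H]1C[C@@H](O[Si](C)(C)C(C)(C)C)[C@H](C)C(=O)[C@@H]1O | intermediate
10 | lactol of 11: trans-fused 2-hydroxy-3-methylidene-5-TBS-oxy-6-methylhexahydro-1-benzofuran-7-one (mixture at the lactol carbon) | C=C1C(O)O[C@@H]2[C@@H]1C[C@@H](O[Si](C)(C)C(C)(C)C)[C@H](C)C2=O | intermediate
11 | (3aR,5R,6S,7aR)-5-[(tert-butyldimethylsilyl)oxy]-6-methyl-3-methylidenehexahydro-1-benzofuran-2,7-dione (trans-fused keto lactone) | C=C1C(=O)O[C@@H]2[C@@H]1C[C@@H](O[Si](C)(C)C(C)(C)C)[C@H](C)C2=O | intermediate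
12 | keto silane: 5-TBS-oxy-6-methyl-3-methylidene-7-(trimethylsilyl)hexahydro-2H-cyclohepta[b]furan-2,8(3H)-dione (C-7 not defined) | C=C1C(=O)O[C@@H]2[C@@H]1C[C@@H](O[Si](C)(C)C(C)(C)C)[C@H](C)C([Si](C)(C)C)C2=O | intermediate
13 | (3aR,5R,6R,8aR)-5-[(tert-butyldimethylsilyl)oxy]-6-methyl-3-methylidene-8-[(trimethylsilyl)oxy]-3,3a,4,5,6,8a-hexahydro-2H-cyclohepta[b]furan-2-one | C=C1C(=O)O[C@@H]2[C@@H]1C[C@@H](O[Si](C)(C)C(C)(C)C)[C@H](C)C=C2O[Si](C)(C)C | intermediate
14 | 7,8-epoxide of 13 (oxirane oxygen anti to the C-6 methyl) | C=C1C(=O)O[C@@H]2[C@@H]1C[C@@H](O[Si](C)(C)C(C)(C)C)[C@H](C)[C@H]3O[C@@]23O[Si](C)(C)C | intermediate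
15 | 7-O-trimethylsilyl ether of 16 | C=C1C(=O)O[C@@H]2[C@@H]1C[C@@H](O[Si](C)(C)C(C)(C)C)[C@H](C)[C@@H](O[Si](C)(C)C)C2=O | intermediate
16 | (3aR,5R,6R,7R,8aR)-5-[(tert-butyldimethylsilyl)oxy]-7-hydroxy-6-methyl-3-methylidenehexahydro-2H-cyclohepta[b]furan-2,8(3H)-dione (expected major C-7 epimer; C-7 is planarised again in step 12) | C=C1C(=O)O[C@@H]2[C@@H]1C[C@@H](O[Si](C)(C)C(C)(C)C)[C@H](C)[C@@H](O)C2=O | intermediate
17 | (E)-but-2-enoate of 16 at the C-7 oxygen | C=C1C(=O)O[C@@H]2[C@@H]1C[C@@H](O[Si](C)(C)C(C)(C)C)[C@H](C)[C@@H](OC(=O)/C=C/C)C2=O | intermediate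
18 | lithium enolate of 17 (C-7/C-8 enolate) | [Li+].C=C1C(=O)O[C@@H]2[C@@H]1C[C@@H](O[Si](C)(C)C(C)(C)C)[C@H](C)C(OC(=O)/C=C/C)=C2[O-] | intermediate
19 | (3aR,5R,6S,7R,8aR)-7-[(E)-but-2-enoyl]-5-[(tert-butyldimethylsilyl)oxy]-7-hydroxy-6-methyl-3-methylidenehexahydro-2H-cyclohepta[b]furan-2,8(3H)-dione (crotonoyl trans, hydroxyl cis to the C-6 methyl) | C=C1C(=O)O[C@@H]2[C@@H]1C[C@@H](O[Si](C)(C)C(C)(C)C)[C@H](C)[C@@](O)(C(=O)/C=C/C)C2=O | intermediate
20 | (3aR,5R,6S,7S,8S,8aR)-7-[(E)-but-2-enoyl]-5-[(tert-butyldimethylsilyl)oxy]-7,8-dihydroxy-6-methyl-3-methylideneoctahydro-2H-cyclohepta[b]furan-2-one (7,8-trans diol) | C=C1C(=O)O[C@@H]2[C@@H]1C[C@@H](O[Si](C)(C)C(C)(C)C)[C@H](C)[C@@](O)(C(=O)/C=C/C)[C@H]2O | intermediate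
21 | (R)-2-methylbutanoic acid | CC[C@@H](C)C(=O)O | starting material
22 | 5-O-TBS ether of the target: (3aR,5R,6S,7S,8S,8aR)-7-[(E)-but-2-enoyl]-5-[(tert-butyldimethylsilyl)oxy]-7-hydroxy-6-methyl-3-methylidene-2-oxooctahydro-2H-cyclohepta[b]furan-8-yl (2R)-2-methylbutanoate | C=C1C(=O)O[C@@H]2[C@@H]1C[C@@H](O[Si](C)(C)C(C)(C)C)[C@H](C)[C@@](O)(C(=O)/C=C/C)[C@H]2OC(=O)[C@H](C)CC | intermediate
23 | (3aR,5R,6S,7S,8S,8aR)-7-[(E)-but-2-enoyl]-5,7-dihydroxy-6-methyl-3-methylidene-2-oxooctahydro-2H-cyclohepta[b]furan-8-yl (2R)-2-methylbutanoate | C=C1C(=O)O[C@@H]2[C@@H]1C[C@@H](O)[C@H](C)[C@@](O)(C(=O)/C=C/C)[C@H]2OC(=O)[C@H](C)CC | target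

**Step count.** Total: 15 steps. Longest linear sequence: 15 steps, from 1 to 23; acid 21 enters in step 14.

**Steps most likely to fail**

1. Step 9. The migration may involve the oxygen-bearing C-8a instead of C-6, the hindered ketone may add the diazoalkane too slowly, or the diazoalkane may undergo dipolar cycloaddition to the methylene lactone. The fallback sets out from 11 and returns at 17. The one-carbon silyl diazoalkane is replaced by the five-carbon acceptor diazo ketone (E)-1-diazopent-3-en-2-one F1, made from (E)-but-2-enoyl chloride and Me3SiCHN2 in MeCN at 0 °C. With BF3·OEt2 in CH2Cl2 at −78 °C its diazo carbon should insert between C-8 and C-6 of 11 to give the 7-crotonoyl β-diketone F2. This diazo ketone is a poor dipole toward the methylene lactone and cannot insert twice. Dimethyldioxirane then hydroxylates C-7 to the hydroxy diketone F3 (C-7 epimer mixture of 19). A catalytic amount of Et3N in CH2Cl2 should move the crotonoyl group from C-7 to the new oxygen (retro-Claisen 1,2-acyl shift) to give 17 and its C-7 epimer, both of which converge in step 12.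

2. Step 12. Deprotonation may occur at the ring-fusion carbon C-8a (epimerising the lactone fusion) or at the γ-position of the crotonate, or the acyl group may be delivered to the face of the methyl group. The fallback sets out from 16 and returns at 19, and replaces the intramolecular acyl shift by an intermolecular aldol addition. 16 is silylated (Et3SiCl, imidazole, DMF) to the triethylsilyl ether F4. LiN(SiMe3)2 and then (E)-but-2-enal at −78 °C should give the aldol adduct F5 by attack of the C-7 enolate anti to the C-6 methyl (mixture at the new carbinol carbon). MnO2 in CH2Cl2 oxidises the allylic alcohol to the enone F6, and AcOH/THF/H2O removes the triethylsilyl group in the presence of the TBS ether to give 19.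

3. Step 13. Hydride may be delivered to the face that carries the crotonoyl group, giving the 7,8-cis diol, or the enone may be reduced competitively. The fallback sets out from 19 and returns at 22, and sets C-8 by inversion instead of by the reduction. If the 8-epimeric alcohol F7 is the main product of the reduction, it is esterified with acid 21 under Mitsunobu conditions (PPh3, diisopropyl azodicarboxylate, toluene, 0 °C → rt). This should invert C-8 and give 22 directly, with the tertiary C-7 hydroxyl inert.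

**Further compounds**

F1 | step 9 | (E)-1-diazopent-3-en-2-one | C/C=C/C(=O)C=[N+]=[N-]
F2 | step 9 | 7-[(E)-but-2-enoyl]-5-TBS-oxy-6-methyl-3-methylidenehexahydro-2H-cyclohepta[b]furan-2,8(3H)-dione (trans-fused; C-7 not defined and largely enolised) | C=C1C(=O)O[C@@H]2[C@@H]1C[C@@H](O[Si](C)(C)C(C)(C)C)[C@H](C)C(C(=O)/C=C/C)C2=O
F3 | step 9 | C-7 epimer mixture of 19 | C=C1C(=O)O[C@@H]2[C@@H]1C[C@@H](O[Si](C)(C)C(C)(C)C)[C@H](C)C(O)(C(=O)/C=C/C)C2=O
F4 | step 12 | 7-O-triethylsilyl ether of 16 | C=C1C(=O)O[C@@H]2[C@@H]1C[C@@H](O[Si](C)(C)C(C)(C)C)[C@H](C)[C@@H](O[Si](CC)(CC)CC)C2=O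
F5 | step 12 | 7-[(E)-1-hydroxybut-2-enyl]-7-triethylsilyloxy analogue of 19 (mixture at the side-chain carbinol) | C=C1C(=O)O[C@@H]2[C@@H]1C[C@@H](O[Si](C)(C)C(C)(C)C)[C@H](C)[C@@](O[Si](CC)(CC)CC)(C(O)/C=C/C)C2=O
F6 | step 12 | 7-O-triethylsilyl ether of 19 | C=C1C(=O)O[C@@H]2[C@@H]1C[C@@H](O[Si](C)(C)C(C)(C)C)[C@H](C)[C@@](O[Si](CC)(CC)CC)(C(=O)/C=C/C)C2=O
F7 | step 13 | C-8 epimer of 20 (7,8-cis diol) | C=C1C(=O)O[C@@H]2[C@@H]1C[C@@H](O[Si](C)(C)C(C)(C)C)[C@H](C)[C@@](O)(C(=O)/C=C/C)[C@@H]2O
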